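| setting | elm | ash | larch | north-east | west |
|---|---|---|---|---|---|
| Q | 16 mM | 16 mM | 16 mM | 16 mM | 16 mM |
| J | 24 mM | 24 mM | 24 mM | 24.0 mM | 24.0 mM |
| D | 3.6 mM | 7.8 mM | 16 mM | 4.00 mM | 17.6 mM |
| remark | run made earlier | run made earlier | run made earlier |  |  |
| time |  |  |  | 10 d | 2.5 d |

| run | time / h | E / % |
|---|---|---|
| elm | 8.00 | 2.1 |
| elm | 15.0 | 3.7 |
| elm | 25.0 | 4.7 |
| elm | 30.0 | 5.4 |
| elm | 40.0 | 6.2 |
| ash | 3.00 | 0.8 |
| ash | 6.00 | 2.4 |
| ash | 12.0 | 5.8 |
| ash | 20.0 | 9.6 |
| ash | 40.0 | 15.0 |
| larch | 3.00 | 2.2 |
| larch | 6.00 | 5.2 |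
| larch | 12.0 | 11.3 |
| larch | 20.0 | 17.1 |
| larch | 40.0 | 27.8 |

(each reading ± 0.3 percentage points)

- which one finishes higher in amount of E, in percent of the Q charged ("neither" within 2 percentage points) (north-east / west / neither)
- amount of E at the end, in percent of the Q charged, north-east
- amount of E at the end, in percent of the Q charged, west

- percent here means Q units held: one Z counts as two
- steps under discussion: D + G -> E; Q + E -> Z; Q + D -> X; Q + J -> G

Early on, elm and larch differ by scale. Q and J make G, and G meets D to give E. Over the first 20.0 h larch gains 17.1% of the Q charged. Elm, taking the mean of its readings at 15.0 h and 25.0 h, gains 4.20%. That is a factor of 4.07 against 4.44 in D.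

Then they part. The carry ratio, E gained in the second 20.0 h over E gained in the first, reads 0.626 in larch but 0.476 in elm, lower, both with the scatter of the readings.

If each span carries over the same ratio of the one before, a first-order fall of the rate, the gains sum to a rest value: the first gain over one minus the ratio. For elm that is 8.02%. North-east is elm with D up by a factor of 1.11, and its 10 d is longer than a span, so the reckoning here gives 8.91%. West is larch with D up by a factor of 1.10, stopped after 3.00 spans, which gives 37.9%, higher.

The forecast names west, with 5% for north-east and 36% for west, both below this reckoning: “West clearly wins”.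

The flasks give west, with 9.08% in north-east and 35.2% in west.

    D + G → E (k = 0.0570 M⁻¹ min⁻¹)
    Q + E → Z (k = 0.0620 M⁻¹ min⁻¹)
    Q + D → X (k = 0.140 M⁻¹ min⁻¹)
    Q + J → G (k = 0.100 M⁻¹ min⁻¹)

North-east has come to rest: Q and D stand at 0% and 0%, and 100 d still gives 9.08%. West has not: Q stands at 0%, but 24% of its D remains, and G holds 15.6% of the Q charged. For a further flask, like west but with 7.0 mM of D, ash's ratio of 0.562 reckons 16.2%, and that flask gives 15.5%. Larch's ratio of 0.626, scaled to west, puts its rest value at 50.3%, and at 25.0 d west stands at 50.5%.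

The data are simulated for substances that don't exist, and the scatter is random.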